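Readings and results come from a simulation for an exercise; noise was put on by code.

I began from the one sum a closed flask keeps: starting material, target, side product and quenched substrate, each counted by the starting material in it, add up to the charge plus the seed of target.

the same everywhere: starting material 0.20 M

| flask | target | protic impurity | remark | time |
|---|---|---|---|---|
| elm | 0.020 M | 0.067 M | run made earlier |  |
| alder | 0.020 M | 0.15 M | run made earlier |  |
| oak | 0.040 M | 0.10 M | run made earlier |  |
| flask | 0.0200 M | 0.100 M |  | 40 h |

| run | time / h | side product / % | target / % | starting material / % |
|---|---|---|---|---|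
| elm | 2.50 | 4.5 | 30.1 | 51.0 |
| elm | 5.00 | 8.7 | 50.9 | 20.9 |
| elm | 10.0 | 12.2 | 65.0 | 2.6 |
| elm | 15.0 | 11.4 | 67.9 | 0 |
| elm | 30.0 | 12.4 | 67.0 | 0 |
| alder | 2.50 | 3.1 | 24.4 | 33.0 |
| alder | 5.00 | 5.6 | 34.7 | 13.7 |
| alder | 10.0 | 6.6 | 40.0 | 1.3 |
| alder | 15.0 | 6.3 | 41.9 | 1.0 |
| alder | 30.0 | 6.6 | 41.3 | 1.3 |
| oak | 2.50 | 7.8 | 48.3 | 31.1 |
| oak | 5.00 | 10.0 | 64.4 | 8.8 |
| oak | 10.0 | 11.2 | 70.2 | 0.3 |
| oak | 15.0 | 10.2 | 70.1 | 0.4 |
| oak | 30.0 | 10.4 | 70.9 | 0 |

(scatter of a reading: 0.5 percentage points)

- a species is counted by the starting material in it: one side product counts as two
- amounts and yields of target count crystals too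
- given per volume of solution although it is solid: crystals
- steps thought possible: starting material + protic impurity -> quenched substrate; starting material -> target; starting material + target -> side product; crystals <-> target; starting material + target -> 2 target

1. the species that holds most of what was charged as starting material, at 40 h (side product / target / starting material)
2. the largest share itself, whichever of these holds it, in percent of the starting material charged

So the last reading of each run gave its quenched substrate by difference. I read two ratios from the same readings: the side product per point of target gained, and what I call the exchange exponent (a selectivity factor), the log of the target's growth over its seed divided by the log of the impurity's fall from its charge. If target grows with [starting material][target] and quench goes with [starting material][protic impurity], time cancels and this exponent holds between runs.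

| Run | Side product per target gained | Quenched substrate | Exchange exponent |
|---|---|---|---|
| elm | 0.218 | 30.6% | 0.777 |
| alder | 0.211 | 60.8% | 0.852 |
| oak | 0.204 | 38.7% | 0.851 |

The means were 0.211 and 0.827. For the flask I took starting material as used up by the asked time, as elm read 0% at 30.0 h. If the flask's impurity, worth 50.0% of the charge, were wholly quenched, the balance gave target 51.3%.

That was the weak link, since every run kept some impurity. The exponent put the flask's remainder at 6.92% of the charge, which raised target to 57.0%. A second pass left 6.09% and target 56.3%, against side product 9.77%.

The forecast said target at 56%: “Interpolating elm and alder gives about 56%”. The flask gave target at 56.2%, with side product 9.74%.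

    starting material + protic impurity → quenched substrate (k = 0.0622 M⁻¹ min⁻¹)
    starting material → target (k = 3.37 × 10⁻⁷ min⁻¹)
    starting material + target → side product (k = 0.00532 M⁻¹ min⁻¹)
    crystals ⇌ target, rate k4*(cs4 - [target]) while solid is left; crystals form when [target] > cs4 (solubility = 0.170 M, k = 0.0756 min⁻¹)
    starting material + target → 2 target (k = 0.0558 M⁻¹ min⁻¹)

In the flask, by 4.00 h, starting material stood at 26.7%, quenched substrate at 40.1% and target at 37.4%. By 20.0 h starting material was down to 0.0241% and target stood at 56.2%, as it did at 400 h, with crystals at 0%, its 0.112 M lying below the 0.17 M where they form. From that target, the exponent put the flask's impurity left at 12.4% of its own charge; it held 12%.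

For the neighbour with 0.025 M of impurity, one pass of the same reckoning ran from 82.3% target, left 7.82% of that impurity and gave 83.1% target. That neighbour gave 83.0%, with 7.4% of its impurity left.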